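The data were computed with constants of no real substance; noise was put on by code.

I decided to try the bench rule on the two earlier runs first, because what matters when repeating this flask is how far that rule can be trusted.

| flask | starting material | gas | enzyme | remark | time |
|---|---|---|---|---|---|
| teal | 0.014 M | 4 mM (held) | 1 µM | run made earlier |  |
| amber | 0.022 M | 4 mM (held) | 1 µM | run made earlier |  |
| flask | 0.010 M | 4.0 mM (held) | 1.0 µM |  | 12 d |

- teal (time / d: target / %): 0.104: 19; 0.333: 50; 1.04: 2; 3.00: 0; 10.0: 0
- amber (time / d: target / %): 0.104: 15; 0.333: 47; 1.04: 3; 3.00: 0; 10.0: 2

(standard deviation of a reading: 2 percentage points)

- at the start none of second substrate is dissolved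
- on the list of suspects stand: starting material + enzyme <-> starting complex; second substrate + starting complex <-> ternary complex; ternary complex -> enzyme + target; enzyme + target -> enzyme + over-reaction product; gas <-> second substrate

- time, not beyond 12 d, at which the flask holds most target
- the amount of target, in percent of the starting material charged, at that time
- the first time at which target reaches 39%, in the same percent, in d

The rule of thumb says that held gas means held second substrate, so the consumption of starting material is pseudo-first-order and curves in percent of the charge coincide. The readings allowed this. At 0.333 d, teal stood at 50% and amber at 47%, though amber's charge was 1.57 times teal's.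

But none of the second substrate is dissolved at the start, and saturation is a small load for this flask. I replaced teal's climb by its mean and asked how long that load would cover it:

load = saturation / charge = 0.400 of the charge

mean pace = 1.50 d⁻¹

store life, the time in which target at the mean pace equals the saturation load = load / pace = 0.266 d

The mean flatters the start: teal's first leg ran at 1.83 d⁻¹, faster than the mean, so my store life was if anything long. It was also shorter than teal's climb, and the flask starts with none of the second substrate dissolved, so I doubted the rule from the start of the climb to the peak.

The forecast put the peak at 0.29 d with 49% (range 44% to 54%) and 0.165 d for reaching 39%, holding that “the peak yield depends on the ratio of the two specificities, not on the starting concentration”.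

The flask peaked at 0.284 d.

    starting material + enzyme ⇌ starting complex (K = 52.1 M⁻¹, k = 6000 M⁻¹ s⁻¹)
    second substrate + starting complex ⇌ ternary complex (K = 4840 M⁻¹, k = 4870 M⁻¹ s⁻¹)
    ternary complex → enzyme + target (k = 0.748 s⁻¹)
    enzyme + target → enzyme + over-reaction product (k = 70.9 M⁻¹ s⁻¹)
    gas ⇌ second substrate, rate k5*(csat - [second substrate]) (kL = 1.75 × 10⁻⁴ s⁻¹)

It held 55.9% there, 6.9 percentage points above the forecast, and passed 39% at 0.148 d. At 0.284 d, dissolved second substrate stood at 0.221 of the charge, not at the saturation load of 0.400. The store life of 0.266 d lay just before the peak, the point at which this reading is worth taking. Scaling the pace with enzyme, a neighbour flask with 6.0 × 10⁻⁷ M of enzyme has a store life of 0.444 d, and its best was 61.7%.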